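1. I started from a one-step world: substrate fed steadily into a flask and lost there by a single pseudo-first-order step climbs to a level and stays there while the feed lasts, and that level is the feed rate times its lifetime.

2. These were the flasks, the readings and the questions.

| flask | substrate | acid | remark | time |
|---|---|---|---|---|
| gamma | 0.010 M (fed, over 15 min) | 0.015 mM | run made earlier |  |
| theta | 0.010 M (fed, over 15 min) | 0.022 mM | run made earlier |  |
| zeta | 0.015 M (fed, over 15 min) | 0.030 mM | run made earlier |  |
| flask | 0.010 M (fed, over 15 min) | 0.0300 mM |  | 15 min |

| run | time / min | substrate / % | target / % |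
|---|---|---|---|
| gamma | 1.33 | 7 | 2 |
| gamma | 2.00 | 9 | 2 |
| gamma | 3.00 | 13 | 4 |
| gamma | 4.00 | 14 | 8 |
| gamma | 6.00 | 22 | 11 |
| gamma | 10.0 | 22 | 28 |
| gamma | 15.0 | 21 | 46 |
| theta | 0.833 | 5 | 0 |
| theta | 2.50 | 11 | 5 |
| theta | 4.00 | 19 | 8 |
| theta | 6.00 | 20 | 16 |
| theta | 10.0 | 21 | 33 |
| theta | 12.0 | 18 | 39 |
| theta | 15.0 | 17 | 55 |
| zeta | 1.33 | 9 | 0 |
| zeta | 2.50 | 8 | 3 |
| zeta | 4.00 | 11 | 11 |
| zeta | 8.00 | 15 | 24 |
| zeta | 15.0 | 16 | 52 |

(readings scatter by 1.5 percentage points)

- acid is the free proton; pH is minus the decimal logarithm of its molar concentration
- a reading or a percentage of target counts all its forms, free or not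
- what has gone from substrate into another species counts as reacted, even if it can come back
- percentages count the whole charge, also what has not yet gone in
- a reading of substrate is of its free form alone

1. part of the substrate that has reacted at 15 min
2. pH of the solution at 15 min

3. So two times mattered: the dosing time, 15 min, and the holding time, meaning the level of free substrate, as a share of the charge, multiplied by the dosing time.

4. I read the holding time in zeta, whose acid equals the flask's: 16 % free substrate gave 2.40 min, shorter than the dosing time. Gamma, with less acid and also less substrate, gave a longer one, 3.15 min.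

5. The ratio of the two times is the level, 16.0 %. I assumed that the flask's smaller substrate charge left the holding time unchanged, so I committed to 84.0 % reacted in the flask, a figure that carries the scatter of 1.5 percentage points of the one reading behind it.

6. The forecast gave 83 %, below my figure, and pH 4.52, reasoning that “target rates show no clear slowing, so I take acid as unchanged”.

7. The flask gave 84.8 % reacted and pH 4.52.

    substrate + acid → weak acid + acid + target (k = 7620 /M/min)
    substrate + weak acid → side product (k = 10.6 /M/min)
    weak acid ⇌ conjugate base + acid, settled at all times (K = 2.50 × 10⁻⁹ M)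
    substrate → weak acid + target (k = 0.0564 /min)
    substrate + target ⇌ idle adduct, settled at all times (K = 390 /M)

8. The flask held 15.4 % free substrate at 7.50 min and 15.2 % at 15.0 min, a holding time of 2.28 min where I had reckoned 2.40 min from zeta's reading, while the half-life of substrate by the acid step alone, the other concentrations as charged, is 3.0 min, short against 15 min. The neighbour, the same flask with 1.2 × 10⁻⁵ M of acid, less than gamma's, ended at 25 % free substrate, a holding time of 3.78 min, longer than the 3.15 min read in gamma, with 74.8 % reacted.

All runs stem from a simulated flask for an exercise.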